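Its constants are made up; the run is a simulation.

Ring closure is slow: D.J, formed from the substrate D and the activator J, closes at 110 °C to the ring Z with a half-life by this step alone of 14.7 s, longer than the 12 s run. While it waits, D can attack it and give the open dimer D.D.J. The next run has to keep D away from D.J.

| setting | Sunday's | Friday's | Monday's | Saturday's | Thursday's |
|---|---|---|---|---|---|
| D | 5.0 × 10⁻⁴ M (in portions, 5, over 10 s) | 5.0 × 10⁻⁴ M | 5.0 × 10⁻⁴ M | 5.0 × 10⁻⁴ M | 5.0 × 10⁻⁴ M (fed, over 10 s) |
| J | 0.525 mM | 0.525 mM | 0.525 mM (fed, over 10 s) | 0.525 mM | 0.525 mM |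
| X | 0.500 mM | 0.500 mM | 0.500 mM | 0.500 mM | 0.500 mM |
| temperature | 110 °C |  | 110 °C | 110 °C |  |
| time | 12 s | 12 s | 12 s | 12 s | 12 s |
| remark | first portion at the start, last at 10 s | everything together at the start at 70 °C, warmed to 110 °C at 10 s | all else is in the flask from the start; the feed brings no volume worth counting | everything together at the start | the addition at 70 °C, then warmed to 110 °C; the feed brings no volume worth counting |

    D + J → D.J (k1 = 120 M⁻¹ s⁻¹, Ea1 = 48.0 kJ mol⁻¹)
    D.J → Z (k2 = 0.047 s⁻¹, Ea2 = 114 kJ mol⁻¹)
    D + D.J → D.D.J (k3 = 47 M⁻¹ s⁻¹, Ea3 = 45.0 kJ mol⁻¹)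
    D + Z ⇌ D.Z, settled at all times (K4 = 920 M⁻¹, ΔH4 = −6.00 kJ mol⁻¹)
    J + X → J.X (k5 = 180 M⁻¹ s⁻¹, Ea5 = 37.0 kJ mol⁻¹)
    (constants at 110 °C)

- percent here means D units held: one D.D.J or D.Z counts as two
- what is said of Z includes D.Z
- at 110 °C the constants are as listed, elsewhere as the activation energies and enthalpies make them
- in an amount of Z, one D.Z counts as one Z

- the flask with the highest share of Z in Z plus D.D.J ("all alike" if they lie within 1.5 percentage points) (Sunday's / Friday's / Monday's / Saturday's / Thursday's / all alike)
- share of Z in Z plus D.D.J at the end, Sunday's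
- share of Z in Z plus D.D.J at the end, Friday's
- share of Z in Z plus D.D.J at the end, Monday's
- share of Z in Z plus D.D.J at the end, Saturday's
- share of Z in Z plus D.D.J at the end, Thursday's

D.J leaves by two exits. Closing gives one Z, while meeting D gives one D.D.J, which counts two in the share. The share made at free D is therefore E/(E + [D]), where E at 110 °C is the closure constant over twice the dimer constant, 0.500 mM, the even-split concentration. This is a selectivity factor written as a concentration. It equals the charge of D, so D standing whole gives 50.0%.

My reckoning goes as follows. Saturday's starts at that even split and climbs as D falls, but D falls slowly. In Saturday's, the half-life of D by step 1 alone, J as charged, is 11.0 s, longer than the 7.7 s in which step 5 alone halves J. Monday's feeds J over 10 s, and my estimate puts its D near the charge and its share near the even split. Sunday's D climbs a staircase of 5 levels with mean 0.300 mM, below the charge. With consumption ignored, that mean level gives 62.5%. Friday's and Thursday's spend 10 s at 70 °C, and closure has the steeper activation energy, 114 kJ mol⁻¹ against 45.0 kJ mol⁻¹, so their even split lies lower while cold. The decision is Sunday's recipe: D in portions at 110 °C, with J and X unchanged.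

The forecast also names Sunday's, with Sunday's 67.5%, Saturday's 62.4%, Monday's 59.8%, Thursday's 56% and Friday's 52.4%. It counted “Z = 1, D.Z = 2, D.D.J = 2”. Its 67.5% for Sunday's stands above my 62.5%.

The simulation gives Sunday's first: Sunday's 62.1%, Saturday's 57.6%, Monday's 54.5%, Thursday's 49.4%, Friday's 45.7%.

At 12.0 s Sunday's still held D.J at 14.3% of the D charged, beside Z at 4.10% and D.D.J at 2.50%, with J at 33.8% of its charge. By 120 s Sunday's J stood at 0.0370%, its D.J at 0.167% and its share at 62.6%. With D.Z taken at two, Sunday's end state gives 67.4%; with one D.Z as one Z it gives 62.1%. Through the even split of 0.500 mM, that 62.1% reads as an effective free D of 0.305 mM, beside the staircase's 0.300 mM. Monday's mean D of 4.61 × 10⁻⁴ M over the first 10 s gives 52.0%, and Monday's share is 54.5%.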